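Atom labels: ring C1 (carries the side chain), C2, C3=C4 (C4 carries C15H2O), C5 (OH), C6; chain C7(=C14H2)–C8H2–C9H=C10H–C11(CH3)(OH)–C12H2O.
Cuts: C5–H (enone reduction), the O–acyl bond on C15, C4–C15 (Morita–Baylis–Hillman), then C1–C7 and C5–O together in one three-component event. In the chain, C12–O (epoxide opening) and C9=C10 (Julia–Kocienski).
Enabling feature: the six-membered ring has a latent mirror plane through C1 and C4. The set C1–C7 bond, C5–O bond (1,3 to it) and C3=C4 alkene is what remains after an alkenylpalladium inserts into cyclohexa-1,4-diene, walks one carbon, and the mirror-symmetric η3-allyl C3–C4–C5 is captured.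
Forward order: the C7–C14 bromodiene ester is assembled first and joined to the intact carbocycle of cyclohexa-1,4-diene (no ring is built). C5 is then oxidised so that C4 can be hydroxymethylated, C15–OH is acylated, and C5=O is reduced.
Stereochemistry: C11 from (R)-2-methylglycidol; E-C9=C10 from the olefination; C1 from ligand-controlled choice between the two enantiotopic allyl termini; C5 (cis to C1) from substrate-controlled Luche reduction.
Key step: step 6

Assumption: the sense of induction in step 6 is extrapolated from the parent cyclohex-2-enyl series, where the (R,R)-bisphosphine is taken to give (S)-configured substitution products. The (S,S)-ligand is therefore used here, and the equally available antipode would replace it if the sense proved opposite.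

Step 1
Reactants: 1 3-bromobut-3-en-1-ol
Product: 2 5-[(3-bromobut-3-en-1-yl)sulfanyl]-1-phenyl-1H-tetrazole
Conditions: 1-phenyl-1H-tetrazole-5-thiol (1.1 equiv), PPh3 (1.2 equiv), DIAD (1.2 equiv), THF, 0 °C to rt
Reagents that add atoms: 1-phenyl-1H-tetrazole-5-thiol, Sc1nnnn1-c1ccccc1
Why: Mitsunobu thioetherification: the acidic tetrazolethiol displaces the activated primary alcohol, the vinylic bromide is inert to the phosphine/azodicarboxylate pair and no stereocentre is involved.

Step 2
Reactants: 2 5-[(3-bromobut-3-en-1-yl)sulfanyl]-1-phenyl-1H-tetrazole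
Product: 3 5-[(3-bromobut-3-en-1-yl)sulfonyl]-1-phenyl-1H-tetrazole
Conditions: (NH4)6Mo7O24·4H2O (10 mol %), 30 % aq H2O2 (5 equiv), EtOH, 0 °C to rt
Reagents that add atoms: hydrogen peroxide, OO
Why: Molybdate-catalysed peroxide oxidation of a sulfide to the sulfone, in which the electron-poor 2-bromoalkene should not be epoxidised.

Step 3
Reactants: 4 (R)-2-methylglycidol, [(2R)-2-methyloxiran-2-yl]methanol
Product: 5 (2S)-2-methyloxirane-2-carbaldehyde (volatile, carried on as a concentrated solution)
Conditions: TEMPO (10 mol %), PhI(OAc)2 (1.1 equiv), CH2Cl2, 0 °C to rt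
Reagents that add atoms: none
Why: Oxoammonium (TEMPO/PhI(OAc)2) oxidation of a primary alcohol stops at the aldehyde and spares the epoxide, and the fully substituted C11 cannot epimerise (its descriptor changes from R to S only because CHO outranks the ring CH2).

Step 4
Reactants: 3 5-[(3-bromobut-3-en-1-yl)sulfonyl]-1-phenyl-1H-tetrazole; 5 (2S)-2-methyloxirane-2-carbaldehyde
Product: 6 (2R)-2-[(1E)-4-bromopenta-1,4-dien-1-yl]-2-methyloxirane
Conditions: KN(SiMe3)2 (1.1 equiv) added to 3 + 5, 1,2-dimethoxyethane, −78 °C to rt
Reagents that add atoms: none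
Why: Julia–Kocienski olefination: addition of the metalated phenyltetrazolyl sulfone to the non-enolisable aldehyde, Smiles rearrangement and anti-elimination of SO2 and tetrazolate should give the E-alkene (potassium counter-ion, polar solvent, α-branched aldehyde), and adding the base to both partners limits self-condensation of 3 while C11 is untouched.

Step 5
Reactants: 6 (2R)-2-[(1E)-4-bromopenta-1,4-dien-1-yl]-2-methyloxirane
Product: 7 (2R,3E)-6-bromo-2-hydroxy-2-methylhepta-3,6-dien-1-yl 2-methylpropanoate
Conditions: iPrCO2H (1.5 equiv), Cs2CO3 (10 mol %), DMF, 60 °C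
Reagents that add atoms: isobutyric acid, CC(C)C(=O)O
Why: Base-buffered SN2 opening of a 2,2-disubstituted epoxide by a carboxylate takes place at the unsubstituted C12, so the C11–O bond is never broken, C11 keeps its configuration, and the primary isobutyrate and the free tertiary alcohol of the target arise together without protecting groups.

Step 6
Reactants: 7 (2R,3E)-6-bromo-2-hydroxy-2-methylhepta-3,6-dien-1-yl 2-methylpropanoate; 8 cyclohexa-1,4-diene
Product: 10 (2R,3E)-2-hydroxy-6-[(1S,5R)-5-hydroxycyclohex-3-en-1-yl]-2-methylhepta-3,6-dien-1-yl 2-methylpropanoate (trans-allylic alcohol), via allyl hydrogen carbonate 9 (not isolated)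
Conditions: 8 (5 equiv), Pd2(dba)3·CHCl3 (2.5 mol %), N,N'-[(1S,2S)-cyclohexane-1,2-diyl]bis[2-(diphenylphosphanyl)benzamide] (7.5 mol %), KHCO3 (2 equiv), THF/H2O 9:1, 60 °C, sealed tube
Reagents that add atoms: potassium hydrogencarbonate, [K+].OC([O-])=O
Why: Proposed new method: zerovalent palladium inserts into the C7–Br bond of 7, the alkenylpalladium adds syn across one of the two equivalent C=C bonds of 8 (new C7–C1 bond, palladium on C6), and because the C1–H is anti to the metal the only syn β-hydrogen sits on C5, so β-hydride elimination and re-insertion move palladium one carbon to C5, where the untouched C3=C4 bond captures it as an η3-allyl (C3–C4–C5) that hydrogencarbonate attacks on the face opposite to the metal before 9 loses CO2. The closest known reaction types are the three-component Heck/Tsuji–Trost couplings of aryl or vinylic halides with non-conjugated dienes (cyclohexa-1,4-diene included) and amine or malonate nucleophiles, and the palladium-catalysed asymmetric hydroxylation of cyclohex-2-enyl carbonates by hydrogencarbonate; new here are the pairing of a 2-bromo-1,4-diene with an oxygen nucleophile and the use of this ligand for both halves of the cascade. No ring is closed. The ring part of the η3-allyl intermediate has a mirror plane through C1 and C4, so C1 and C5 become stereocentres together in the C–O bond-forming event: their trans relation follows from syn carbopalladation plus anti attack, and the absolute sense follows from the chiral pocket of the bisphosphine, which selects one of the two enantiotopic allyl termini as it does in the parent cyclohexenyl system. Attack at either terminus gives the same constitution and all four sp2 carbons of 8 are equivalent, so neither the insertion nor the capture poses a regiochemical question. Chemoselectivity rests on the excess of the unhindered cis-alkene 8 over the E-alkene of 7 that is flanked by the fully substituted C11, on the inertness of the alcohol product to re-ionisation, and on capture fast enough that palladium–palladium exchange cannot invert the allyl face and erode the selectivity at C1.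

Step 7
Reactants: 10 (2R,3E)-2-hydroxy-6-[(1S,5R)-5-hydroxycyclohex-3-en-1-yl]-2-methylhepta-3,6-dien-1-yl 2-methylpropanoate
Product: 11 (2R,3E)-2-hydroxy-2-methyl-6-[(1S)-5-oxocyclohex-3-en-1-yl]hepta-3,6-dien-1-yl 2-methylpropanoate
Conditions: Dess–Martin periodinane (1.2 equiv), CH2Cl2, 0 °C to rt
Reagents that add atoms: none
Why: Dess–Martin oxidation converts the secondary allylic alcohol into the enone while the tertiary alcohol, the ester and the skipped diene are inert; the provisional C5 centre is given up on purpose so that C4 becomes nucleophilic in the next step, and C1 is not enolisable.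

Step 8
Reactants: 11 (2R,3E)-2-hydroxy-2-methyl-6-[(1S)-5-oxocyclohex-3-en-1-yl]hepta-3,6-dien-1-yl 2-methylpropanoate
Product: 12 (2R,3E)-2-hydroxy-6-[(1S)-4-(hydroxymethyl)-5-oxocyclohex-3-en-1-yl]-2-methylhepta-3,6-dien-1-yl 2-methylpropanoate
Conditions: 37 % aq HCHO (3 equiv), DMAP (30 mol %), THF/H2O, rt
Reagents that add atoms: formaldehyde, C=O
Why: Morita–Baylis–Hillman hydroxymethylation: DMAP adds to C3 of the only enone present, the C4 enolate captures formaldehyde and loss of DMAP restores the C3=C4 bond, as is well known for cyclohex-2-enone itself.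

Step 9
Reactants: 12 (2R,3E)-2-hydroxy-6-[(1S)-4-(hydroxymethyl)-5-oxocyclohex-3-en-1-yl]-2-methylhepta-3,6-dien-1-yl 2-methylpropanoate
Product: 13 (2R,3E)-2-hydroxy-2-methyl-6-[(1S)-4-{[(2-methylpropanoyl)oxy]methyl}-5-oxocyclohex-3-en-1-yl]hepta-3,6-dien-1-yl 2-methylpropanoate
Conditions: (iPrCO)2O (1.2 equiv), pyridine (3 equiv), CH2Cl2, 0 °C
Reagents that add atoms: isobutyric anhydride, CC(C)C(=O)OC(=O)C(C)C
Why: Acylation with an anhydride discriminates the unhindered primary allylic alcohol from the tertiary C11 alcohol on steric grounds, and at this stage no secondary alcohol competes.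

Step 10
Reactants: 13 (2R,3E)-2-hydroxy-2-methyl-6-[(1S)-4-{[(2-methylpropanoyl)oxy]methyl}-5-oxocyclohex-3-en-1-yl]hepta-3,6-dien-1-yl 2-methylpropanoate
Product: 14 (2R,3E)-2-hydroxy-6-[(1S,5S)-5-hydroxy-4-{[(2-methylpropanoyl)oxy]methyl}cyclohex-3-en-1-yl]-2-methylhepta-3,6-dien-1-yl 2-methylpropanoate (target)
Conditions: CeCl3·7H2O (1.1 equiv), NaBH4 (1.1 equiv), MeOH, −78 °C
Reagents that add atoms: none
Why: Luche reduction: the cerium-modified borohydride attacks the carbonyl (1,2) rather than C3, and axial delivery to the half-chair that holds the C1 side chain equatorial should give the pseudo-equatorial 5S alcohol cis to C1, as in the reduction of carvone to cis-carveol.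

Compound list
1 | 3-bromobut-3-en-1-ol | C=C(Br)CCO | starting material
2 | 5-[(3-bromobut-3-en-1-yl)sulfanyl]-1-phenyl-1H-tetrazole | C=C(Br)CCSc1nnnn1-c1ccccc1 | intermediate
3 | 5-[(3-bromobut-3-en-1-yl)sulfonyl]-1-phenyl-1H-tetrazole | C=C(Br)CCS(=O)(=O)c1nnnn1-c1ccccc1 | intermediate
4 | (R)-2-methylglycidol, [(2R)-2-methyloxiran-2-yl]methanol | OC[C@]1(C)CO1 | starting material
5 | (2S)-2-methyloxirane-2-carbaldehyde | O=C[C@]1(C)CO1 | intermediate
6 | (2R)-2-[(1E)-4-bromopenta-1,4-dien-1-yl]-2-methyloxirane | C=C(Br)C/C=C/[C@]1(C)CO1 | intermediate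
7 | (2R,3E)-6-bromo-2-hydroxy-2-methylhepta-3,6-dien-1-yl 2-methylpropanoate | C=C(Br)C/C=C/[C@@](C)(O)COC(=O)C(C)C | intermediate
8 | cyclohexa-1,4-diene | C1=CCC=CC1 | starting material
9 | hydrogen carbonate half-ester of 10 at the ring oxygen (1S,5R ring, not isolated) | C=C(C/C=C/[C@@](C)(O)COC(=O)C(C)C)[C@H]1CC=C[C@H](OC(=O)O)C1 | intermediate
10 | (2R,3E)-2-hydroxy-6-[(1S,5R)-5-hydroxycyclohex-3-en-1-yl]-2-methylhepta-3,6-dien-1-yl 2-methylpropanoate | C=C(C/C=C/[C@@](C)(O)COC(=O)C(C)C)[C@H]1CC=C[C@H](O)C1 | intermediate
11 | (2R,3E)-2-hydroxy-2-methyl-6-[(1S)-5-oxocyclohex-3-en-1-yl]hepta-3,6-dien-1-yl 2-methylpropanoate | C=C(C/C=C/[C@@](C)(O)COC(=O)C(C)C)[C@H]1CC=CC(=O)C1 | intermediate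
12 | (2R,3E)-2-hydroxy-6-[(1S)-4-(hydroxymethyl)-5-oxocyclohex-3-en-1-yl]-2-methylhepta-3,6-dien-1-yl 2-methylpropanoate | C=C(C/C=C/[C@@](C)(O)COC(=O)C(C)C)[C@H]1CC=C(CO)C(=O)C1 | intermediate
13 | (2R,3E)-2-hydroxy-2-methyl-6-[(1S)-4-{[(2-methylpropanoyl)oxy]methyl}-5-oxocyclohex-3-en-1-yl]hepta-3,6-dien-1-yl 2-methylpropanoate | C=C(C/C=C/[C@@](C)(O)COC(=O)C(C)C)[C@H]1CC=C(COC(=O)C(C)C)C(=O)C1 | intermediate
14 | (2R,3E)-2-hydroxy-6-[(1S,5S)-5-hydroxy-4-{[(2-methylpropanoyl)oxy]methyl}cyclohex-3-en-1-yl]-2-methylhepta-3,6-dien-1-yl 2-methylpropanoate | C=C(C/C=C/[C@@](C)(O)COC(=O)C(C)C)[C@H]1CC=C(COC(=O)C(C)C)[C@@H](O)C1 | target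

Total steps: 10. Longest linear sequence: 9 (steps 1, 2, 4, 5, 6, 7, 8, 9, 10).

Steps most likely to fail

Step 6. Four things may go wrong:
- After β-hydride elimination the metal hydride may let the conjugated diene go instead of re-inserting.
- The excess diene may act as a hydrogen donor and reduce the C–Br bond.
- The C6–Pd bond may add 5-exo to the C9=C10 alkene.
- The ligand may discriminate the two allyl termini poorly.

The fallback uses known chemistry, sets out from 7 and returns at 11.
- Miyaura borylation of 7 (B2pin2, PdCl2(dppf), KOAc, dioxane, 80 °C) should give the pinacol alkenylboronate F1.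
- Hayashi–Miyaura 1,4-addition of F1 to commercial cyclohex-2-enone with [Rh(acac)(C2H4)2] and (S)-BINAP in dioxane/H2O should give the (S)-3-alkenylcyclohexanone F2.
- Kinetic deprotonation on the side remote from the branched substituent (LiN(iPr)2, Me3SiCl present, THF, −78 °C) should give the doubly silylated enol ether F3. Regiocontrol is the weak point of this detour.
- Saegusa–Ito oxidation with Pd(OAc)2 in MeCN should give the silyl-protected enone F4.
- Citric acid in MeOH frees the tertiary alcohol of F4 and returns the route to 11.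

Step 5. The carboxylate may open the allylic epoxide at the tertiary allylic C11 or in the SN2' sense at C9. The tertiary alkoxide may also shuffle the acyl group between molecules. The fallback sets out from 6 and returns at 7, and it separates ring opening from acyl transfer. Aqueous NaOH in DMSO at rt should open the epoxide at C12 to give the diol F5. F5 is then esterified only at its primary hydroxyl with (iPrCO)2O and pyridine in CH2Cl2 at 0 °C to give 7.

Step 10. Hydride may be delivered to C3 with SN2' loss of the allylic carboxylate. The C15 acyl group may also migrate to the new C5 alkoxide. The fallback sets out from 12 and returns at 14, and it inverts the order of events. Luche reduction of the hydroxymethyl enone 12 (CeCl3·7H2O, NaBH4, MeOH, −78 °C), which has no allylic leaving group, should give the cis-diol F6. Site-selective esterification of the primary allylic hydroxyl of F6 (isobutyryl chloride, 2,4,6-collidine, CH2Cl2, −78 °C) then gives 14.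

Further compounds
F1 | step 6 | (2R,3E)-2-hydroxy-2-methyl-6-(4,4,5,5-tetramethyl-1,3,2-dioxaborolan-2-yl)hepta-3,6-dien-1-yl 2-methylpropanoate | C=C(C/C=C/[C@@](C)(O)COC(=O)C(C)C)B1OC(C)(C)C(C)(C)O1
F2 | step 6 | (2R,3E)-2-hydroxy-2-methyl-6-[(1S)-3-oxocyclohexyl]hepta-3,6-dien-1-yl 2-methylpropanoate | C=C(C/C=C/[C@@](C)(O)COC(=O)C(C)C)[C@H]1CCCC(=O)C1
F3 | step 6 | (2R,3E)-2-methyl-2-[(trimethylsilyl)oxy]-6-{(1S)-3-[(trimethylsilyl)oxy]cyclohex-3-en-1-yl}hepta-3,6-dien-1-yl 2-methylpropanoate | C=C(C/C=C/[C@@](C)(O[Si](C)(C)C)COC(=O)C(C)C)[C@H]1CCC=C(O[Si](C)(C)C)C1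
F4 | step 6 | (2R,3E)-2-methyl-6-[(1S)-5-oxocyclohex-3-en-1-yl]-2-[(trimethylsilyl)oxy]hepta-3,6-dien-1-yl 2-methylpropanoate | C=C(C/C=C/[C@@](C)(O[Si](C)(C)C)COC(=O)C(C)C)[C@H]1CC=CC(=O)C1
F5 | step 5 | (2R,3E)-6-bromo-2-methylhepta-3,6-diene-1,2-diol | C=C(Br)C/C=C/[C@@](C)(O)CO
F6 | step 10 | (2R,3E)-2-hydroxy-6-[(1S,5S)-5-hydroxy-4-(hydroxymethyl)cyclohex-3-en-1-yl]-2-methylhepta-3,6-dien-1-yl 2-methylpropanoate | C=C(C/C=C/[C@@](C)(O)COC(=O)C(C)C)[C@H]1CC=C(CO)[C@@H](O)C1
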